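(All constants are made up, and the outcome is calculated.)

In this flask the sum of substrate, target and over-reaction product stays at the substrate charged, and the sum of spent and fresh carrier stays at the carrier charged, so you can follow how each sum is shared out.

substrate 0.20 M; salt in the second phase 1.00 equiv; spent carrier 5 mol%; time 25 h; volume of the second phase over the first 2.0

    spent carrier + salt in the second phase ⇌ fresh carrier + spent salt in the second phase (K1 = 0.98, k1 = 0.43 /M/min)
    substrate + fresh carrier → target + spent carrier (k2 = 0.92 /M/min)
    target → over-reaction product (k3 = 0.0017 /min)

- in the second phase: salt in the second phase, spent salt in the second phase; everything else is in the first
- charges count per volume of the first phase; a concentration in a rate is the amount of a species over the volume of its own phase; every rate counts per litre of the first phase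
- the reaction counts as stopped when no species that holds the substrate changes by six tenths of a point or more over the second half of the time
- run time (flask): 25 h

1. which holds at 25 h: what has brought the reaction to rest, or that it has not come to rest (it is still moving / forward and back rates have come level / no working catalyst is left / the salt in the second phase has run out first / all of the substrate has reacted)
2. target at 25 h, in percent of the substrate charged
3. over-reaction product at 25 h, in percent of the substrate charged

My own reckoning climbs a ladder of times. With concentrations as charged, the salt stands at 0.100 M in its own phase, fresh carrier has a half-life of 0.063 h by the second step, and spent carrier has one of 0.27 h by the forward first step. Since both are far shorter than the 6.8 h half-life of target, the carrier reaches its steady split first. At the start, with no spent salt yet, fresh over spent is 0.234, so fresh carrier holds 18.9 % of the carrier, or 0.00189 M, and spent carrier is the resting state.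

On the slow rung, target is made and lost. Take the second step's constant times [substrate][fresh carrier], divide by the third step's constant, and you have the level of target at which making equals loss. Call it the ceiling. At the start it is 103 % of the substrate charged, a level higher than the charge, so at first it holds nothing down. It then sinks with [substrate] and [fresh carrier] while target climbs, and target peaks where the two cross. The run lasts 3.68 half-lives of target, so I expect that crossing to lie inside it, with the flask still moving. My reckoning stops there, without a yield.

The forecast goes further: it is still moving, with target at 17.8 % and over-reaction product at 67 %. Its ground is that “Neither salt nor substrate has run out, and step 2 is irreversible, so the system is still moving”.

The simulation gives: it is still moving, with target at 17.9 % and over-reaction product at 66.6 %.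

At 25.0 h this flask still holds 15.4 % substrate, and its ceiling has sunk to 7.51 %, lower than target; target is made at 0.419 of the rate it is used. At that same time the neighbour flask with 2 mol% of spent carrier has a ceiling of 12.5 %, also lower than its target of 17.2 %. Left until 250 h, this flask's ceiling is 0.0393 %, substrate is 0.896 %, target is 0.0432 %, and over-reaction product has reached 99.1 %.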